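**Plan**

- Positions follow labdane numbering (ring A: C1–C5 and C10; ring B: C5–C10; C17 on C8; C18/C19 on C4; C20 on C10; side chain C11–C16); "syn" and "anti" refer to the C10 methyl group.
- Retrosynthesis cuts C14=C15 and C12=C13 (two olefinations), then C11–C12, C9–C11 and C8–C17 (appendages hung on a C8 carbonyl), then the two C4–CH3 bonds, and last C5–C6, which opens ring B to an achiral dienone aldehyde.
- Enabling feature: C10 is a quaternary, methyl-bearing carbon whose ring A neighbours C1 and C5 map onto the two enantiotopic β-carbons of a 4-alkyl-4-methylcyclohexa-2,5-dienone, and C6, the ring B atom bonded to C5, carries oxygen at the level an acyl-anion carbon delivers.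
- Forward: ring A is made first as the dienone (annulation, dehydrogenation); ring B closes by carbene-catalysed acyl-anion addition of C6 to C5; ring A is trimmed (gem-dimethyl, C3 deoxygenation); the C6 carbonyl is moved to C8 to bring in C11/C12 and C17, moved back, reduced and acetylated; the diene is finished last.
- Stereochemistry: C10 from the chiral carbene's choice of enone arm; C5 by equilibration α to the C6 ketone (trans fusion); C9 by kinetic protonation of a C8 enolate anti to the C10 methyl; C6 by hydride attack anti to the axial C4/C10 methyls; 12E from cross-metathesis.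

Key step: step 6

Assumption: which antipode of the triazolium precatalyst attacks the enone arm leading to (10R)-15 is to be fixed in the first run; both antipodes are commercial and the route is written for that one.

**Route**

Step 1
Reactants: 1 propanal; 2 cyclohexylamine
Product: 3 N-propylidenecyclohexanamine
Conditions: K2CO3, neat, 0 °C to rt; distil
Reagents that add atoms: none
Why: Imine (Schiff base) condensation of an unhindered aldehyde with a primary amine masks propanal against self-aldol reaction and allows clean α-metalation.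

Step 2
Reactants: 3 N-propylidenecyclohexanamine; 4 5-bromopent-1-ene
Product: 6 rac-2-methylhept-6-enal, via alkylated imine 5 (not isolated)
Conditions: LiN(iPr)2, THF, −78 to 0 °C; then 4, −78 °C to rt; then aq oxalic acid, rt
Reagents that add atoms: water, O
Why: Metalloenamine (aza-enolate) alkylation by SN2 displacement on a primary bromide, followed by imine hydrolysis, should give the α-branched aldehyde without the polyalkylation and aldol problems of a free aldehyde enolate.

Step 3
Reactants: 6 rac-2-methylhept-6-enal; 7 methyl vinyl ketone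
Product: 10 rac-4-methyl-4-(pent-4-en-1-yl)cyclohex-2-en-1-one, via enamine 8 (not isolated), via keto aldehyde 9 (not isolated)
Conditions: pyrrolidine (1.1 equiv), toluene, reflux (Dean–Stark); then 7, rt to 60 °C; then AcOH, NaOAc, H2O, reflux
Reagents that add atoms: none
Why: Robinson annulation in its Stork enamine form: the enamine of the α-branched aldehyde adds to the enone to build the quaternary carbon, and buffered hydrolysis with intramolecular aldol condensation of the 1,5-keto aldehyde gives the 4,4-disubstituted cyclohexenone, whose racemic stereocentre vanishes in step 4.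

Step 4
Reactants: 10 rac-4-methyl-4-(pent-4-en-1-yl)cyclohex-2-en-1-one
Product: 11 4-methyl-4-(pent-4-en-1-yl)cyclohexa-2,5-dien-1-one
Conditions: DDQ, 1,4-dioxane, reflux
Reagents that add atoms: none
Why: DDQ dehydrogenation of a 4,4-disubstituted cyclohex-2-enone (hydride abstraction from the dienol) gives the cross-conjugated, achiral dienone; the quaternary C4 rules out aromatisation and the isolated terminal alkene is not oxidised.

Step 5
Reactants: 11 4-methyl-4-(pent-4-en-1-yl)cyclohexa-2,5-dien-1-one
Product: 13 4-(1-methyl-4-oxocyclohexa-2,5-dien-1-yl)butanal, via ozonide 12 (not isolated)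
Conditions: O3, CH2Cl2, −78 °C, Sudan Red 7B as end-point indicator; then PPh3, −78 °C to rt
Reagents that add atoms: ozone, [O-][O+]=O
Why: Ozonolysis with reductive work-up: ozone attacks the electron-rich terminal alkene far faster than the electron-poor dienone double bonds, and triphenylphosphine reduces the ozonide to the aldehyde.

Step 6
Reactants: 13 4-(1-methyl-4-oxocyclohexa-2,5-dien-1-yl)butanal
Product: 15 (5R,10R)-10-methyl-trans-decal-1-ene-3,6-dione, via cis-fused dione 14 (not isolated)
Conditions: aminoindanol-derived triazolium salt [5a,10b-dihydro-2-(pentafluorophenyl)-4H,6H-indeno[2,1-b][1,2,4]triazolo[4,3-d][1,4]oxazin-2-ium tetrafluoroborate, one antipode] (10 mol %), KN(SiMe3)2 (10 mol %), toluene, 23 °C; then DBU (0.2 equiv), rt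
Reagents that add atoms: none
Why: The carbene freed from the triazolium salt adds to the aldehyde and, after proton transfer, gives the Breslow intermediate, whose nucleophilic carbon (C6) adds in conjugate fashion to C5 of one enone arm before proton transfer and loss of the carbene release the 1,4-dione (intramolecular Stetter reaction). The closest known reaction type is the triazolium-carbene-catalysed intramolecular Stetter desymmetrisation of 4,4-disubstituted cyclohexa-2,5-dienones by tethered aliphatic aldehydes, and six-membered rings are known to close in intramolecular Stetter reactions of aliphatic aldehydes. Ring B closes in the 6-exo-trig mode, and because the three-carbon tether reaches C5 only from the dienone face on which it is attached, the adduct 14 formed first is cis-fused. C10 becomes a stereocentre because only one of the two enantiotopic enone arms is attacked, a choice made by the chiral carbene, whose aminoindanol backbone and N-aryl group shield one quadrant around the Breslow carbon. C5 lies α to the new C6 ketone and is epimerised by DBU to the trans ring fusion, expected to be the more stable one (as for 6-oxo steroids with the same A/B pattern), so it is under thermodynamic control. The step needs enantiotopic-arm selectivity and 1,4- over 1,2-addition: the substrate offers two identical, doubly activated acceptors and no stereocentre that could oppose the catalyst, the tether places the β-carbon in a six-membered arrangement while the dienone carbonyl stays out of reach, and the aldehyde is unbranched at its α-carbon so carbene addition is not slowed.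

Step 7
Reactants: 15 (5R,10R)-10-methyl-trans-decal-1-ene-3,6-dione
Product: 16 (5R,10R)-6,6-ethylenedioxy-10-methyl-trans-decal-1-en-3-one
Conditions: ethylene glycol, TsOH·H2O (cat.), benzene, reflux (Dean–Stark)
Reagents that add atoms: ethylene glycol, OCCO
Why: Acid-catalysed ketalisation (dioxolane formation) is selective for the saturated C6 ketone because the conjugated C3 carbonyl is less electrophilic, as in the standard monoketalisation of bicyclic enediones; no stereocentre is formed.

Step 8
Reactants: 16 (5R,10R)-6,6-ethylenedioxy-10-methyl-trans-decal-1-en-3-one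
Product: 17 (5S,10R)-6,6-ethylenedioxy-4,4,10-trimethyl-trans-decal-1-en-3-one
Conditions: KOtBu (4 equiv), MeI (8 equiv), THF/tBuOH, 0 °C to rt
Reagents that add atoms: iodomethane, CI
Why: Exhaustive α'-alkylation of the enone: C4 is the only enolisable position (C2 is vinylic and the quaternary C10 excludes γ-deprotonation), so two rounds of cross-conjugated enolate formation and SN2 methylation install the gem-dimethyl group without creating a stereocentre.

Step 9
Reactants: 17 (5S,10R)-6,6-ethylenedioxy-4,4,10-trimethyl-trans-decal-1-en-3-one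
Product: 18 (5S,10R)-6,6-ethylenedioxy-4,4,10-trimethyl-trans-decalin-3-one
Conditions: H2 (1 atm), 10 % Pd/C, EtOAc, rt
Reagents that add atoms: none
Why: Heterogeneous catalytic hydrogenation saturates the disubstituted C1=C2 bond, leaving the hindered ketone and the dioxolane intact.

Step 10
Reactants: 18 (5S,10R)-6,6-ethylenedioxy-4,4,10-trimethyl-trans-decalin-3-one
Product: 21 (5R,10S)-4,4,10-trimethyl-trans-decalin-6-one, via hydrazone 19 (not isolated), via deoxygenated ketal 20 (not isolated)
Conditions: N2H4·H2O, KOH, diethylene glycol, 130 °C then 200 °C; cool; then 3 M aq HCl, THF, rt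
Reagents that add atoms: water, O
Why: Wolff–Kishner reduction in the Huang-Minlon manner removes the neopentyl C3 carbonyl, as is routine for 4,4-dimethyl-3-oxo terpenoids, while the base-stable dioxolane guards C6; acidifying the same mixture hydrolyses the ketal, and C5, again α to a carbonyl, is expected to keep the thermodynamically preferred trans fusion.

Step 11
Reactants: 21 (5R,10S)-4,4,10-trimethyl-trans-decalin-6-one
Product: 22 (5R,10S)-4,4,10-trimethyl-trans-decal-7-en-6-one
Conditions: 2-iodoxybenzoic acid (IBX, 2.5 equiv), DMSO/fluorobenzene, 70 °C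
Reagents that add atoms: none
Why: IBX-mediated α,β-dehydrogenation of a ketone through its enol can only desaturate C7–C8, because the other α-carbon (C5) has only quaternary neighbours.

Step 12
Reactants: 22 (5R,10S)-4,4,10-trimethyl-trans-decal-7-en-6-one
Product: 23 (5R,7R,8R,10S)-7,8-epoxy-4,4,10-trimethyl-trans-decalin-6-one
Conditions: 30 % aq H2O2, NaOH (0.5 equiv), MeOH, 0 °C to rt
Reagents that add atoms: hydrogen peroxide, OO
Why: Weitz–Scheffer nucleophilic epoxidation: hydroperoxide adds to C8 from the face anti to the C10 methyl (which is 1,3-diaxial to the other face) and the enolate closes the epoxide on the same face; both new centres are consumed in steps 13 and 14.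

Step 13
Reactants: 23 (5R,7R,8R,10S)-7,8-epoxy-4,4,10-trimethyl-trans-decalin-6-one
Product: 25 (5R,8R,10S)-4,4,10-trimethyl-trans-decal-6-en-8-ol, via epoxy hydrazone 24 (not isolated)
Conditions: N2H4·H2O, AcOH (cat.), MeOH, 0 °C to rt
Reagents that add atoms: none
Why: Wharton transposition: the hydrazone of the α,β-epoxy ketone fragments with epoxide opening and loss of N2, moving the double bond to C6=C7 and leaving the oxygen on C8 with the configuration inherited from the epoxide.

Step 14
Reactants: 25 (5R,8R,10S)-4,4,10-trimethyl-trans-decal-6-en-8-ol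
Product: 26 (5R,10S)-4,4,10-trimethyl-trans-decal-6-en-8-one
Conditions: Dess–Martin periodinane, CH2Cl2, 0 °C to rt
Reagents that add atoms: none
Why: Dess–Martin oxidation of a secondary allylic alcohol gives the transposed enone under non-basic conditions that leave the γ-centre C5 alone.

Step 15
Reactants: 26 (5R,10S)-4,4,10-trimethyl-trans-decal-6-en-8-one
Product: 29 (5R,10R)-4,4,10-trimethyl-9-methylidene-trans-decal-6-en-8-one, via Mannich base 27 (not isolated), via ammonium iodide 28 (not isolated)
Conditions: LiN(iPr)2, THF, −78 °C; Me2N=CH2+ I−, −78 °C to rt; then MeI, MeOH, rt; then aq NaHCO3, CH2Cl2, rt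
Reagents that add atoms: N,N-dimethylmethyleneiminium iodide (Eschenmoser's salt), C=[N+](C)C.[I-]
Why: α-Methylenation by Mannich reaction of the kinetic lithium enolate (C9 is the only α-position with hydrogens, the γ-hydrogen at C5 being buried between two quaternary carbons) followed by exhaustive methylation and E1cB elimination; the labile exocyclic enone is used at once.

Step 16
Reactants: 29 (5R,10R)-4,4,10-trimethyl-9-methylidene-trans-decal-6-en-8-one
Product: 30 (5R,9S,10R)-9-allyl-4,4,10-trimethyl-trans-decal-6-en-8-one
Conditions: CH2=CHMgBr (1.5 equiv), CuBr·SMe2 (10 mol %), THF, −78 °C; then AcOH/THF, −78 °C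
Reagents that add atoms: vinylmagnesium bromide, C=C[Mg]Br
Why: Copper-catalysed conjugate addition of the vinyl Grignard reagent to the open exocyclic terminus C11 (C6 is shielded by C5 and the C4 methyls) gives the C8 enolate, and its kinetic protonation at C9 anti to the adjacent axial C10 methyl places the allyl chain syn to that methyl (9S), which direct enolate allylation, with the electrophile entering anti, would not do.

Step 17
Reactants: 30 (5R,9S,10R)-9-allyl-4,4,10-trimethyl-trans-decal-6-en-8-one
Product: 31 (5R,8R,9S,10R)-9-allyl-8-{[isopropoxy(dimethyl)silyl]methyl}-4,4,10-trimethyl-trans-decal-6-en-8-ol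
Conditions: (iPrO)Me2SiCH2MgCl [from (iPrO)Me2SiCH2Cl, Mg, THF], THF, 0 °C; then aq NH4Cl
Reagents that add atoms: (chloromethyl)isopropoxydimethylsilane, CC(C)O[Si](C)(C)CCl, used as its Grignard reagent (isopropoxydimethylsilyl)methylmagnesium chloride, CC(C)O[Si](C)(C)C[Mg]Cl
Why: 1,2-Addition of the weakly basic α-silyl Grignard reagent (a hydroxymethyl anion equivalent) to the enone carbonyl is expected anti to the C10 methyl, and the C8 configuration is of no consequence because C8 becomes trigonal again in step 20.

Step 18
Reactants: 31 (5R,8R,9S,10R)-9-allyl-8-{[isopropoxy(dimethyl)silyl]methyl}-4,4,10-trimethyl-trans-decal-6-en-8-ol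
Product: 32 (5R,8R,9S,10R)-9-allyl-8-(hydroxymethyl)-4,4,10-trimethyl-trans-decal-6-en-8-ol
Conditions: 30 % aq H2O2, KF, KHCO3, THF/MeOH, rt
Reagents that add atoms: hydrogen peroxide, OO
Why: Tamao oxidation converts the C17–Si bond into C17–OH; under bicarbonate buffering it should outrun Peterson elimination of the β-hydroxysilane, and the unactivated alkenes do not react with basic peroxide.

Step 19
Reactants: 32 (5R,8R,9S,10R)-9-allyl-8-(hydroxymethyl)-4,4,10-trimethyl-trans-decal-6-en-8-ol
Product: 33 [(5R,8R,9S,10R)-9-allyl-8-hydroxy-4,4,10-trimethyl-trans-decal-6-en-8-yl]methyl acetate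
Conditions: Ac2O (1.2 equiv), pyridine, CH2Cl2, 0 °C to rt
Reagents that add atoms: acetic anhydride, CC(=O)OC(C)=O
Why: Chemoselective O-acylation of the primary C17 hydroxyl over the hindered tertiary C8 hydroxyl installs one of the two target acetates and shields C17 from the oxidant of step 20.

Step 20
Reactants: 33 [(5R,8R,9S,10R)-9-allyl-8-hydroxy-4,4,10-trimethyl-trans-decal-6-en-8-yl]methyl acetate
Product: 34 [(5R,9S,10S)-9-allyl-4,4,10-trimethyl-6-oxo-trans-decal-7-en-8-yl]methyl acetate
Conditions: [C5H5NH][CrO3Cl] (pyridinium chlorochromate), 4 Å molecular sieves, CH2Cl2, rt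
Reagents that add atoms: pyridinium chlorochromate, [O-][Cr](=O)(=O)Cl.c1cc[nH+]cc1
Why: Dauben–Babler oxidative transposition: the tertiary allylic chromate ester undergoes a [3,3] shift to C6 and is oxidised there, so C8 ends up on the C7=C8 double bond bearing C17 and C6 is a carbonyl again (its oxygen coming from the chromate); the acetate and the terminal alkene are inert.

Step 21
Reactants: 34 [(5R,9S,10S)-9-allyl-4,4,10-trimethyl-6-oxo-trans-decal-7-en-8-yl]methyl acetate
Product: 35 [(5R,6S,9S,10S)-9-allyl-6-hydroxy-4,4,10-trimethyl-trans-decal-7-en-8-yl]methyl acetate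
Conditions: NaBH4, CeCl3·7H2O, MeOH, −78 to −20 °C
Reagents that add atoms: none
Why: Luche 1,2-reduction: hydride adds to C6 from the face anti to the two syn-axial methyls on C4 and C10, so the hydroxyl ends up axial and syn to the C10 methyl (6S), and the cold, short, weakly basic conditions spare the acetate and the γ-centre C9.

Step 22
Reactants: 35 [(5R,6S,9S,10S)-9-allyl-6-hydroxy-4,4,10-trimethyl-trans-decal-7-en-8-yl]methyl acetate
Product: 36 [(5R,6S,9S,10S)-6-acetoxy-9-allyl-4,4,10-trimethyl-trans-decal-7-en-8-yl]methyl acetate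
Conditions: Ac2O, Et3N, DMAP (cat.), CH2Cl2, rt
Reagents that add atoms: acetic anhydride, CC(=O)OC(C)=O
Why: DMAP-catalysed acylation of the hindered axial secondary alcohol proceeds at oxygen with retention at C6.

Step 23
Reactants: 36 [(5R,6S,9S,10S)-6-acetoxy-9-allyl-4,4,10-trimethyl-trans-decal-7-en-8-yl]methyl acetate
Product: 37 [(5R,6S,9S,10S)-6-acetoxy-4,4,10-trimethyl-9-[(2E)-3-methyl-4-oxobut-2-en-1-yl]-trans-decal-7-en-8-yl]methyl acetate
Conditions: methacrolein (10 equiv), second-generation Hoveyda–Grubbs catalyst RuCl2(=CH-C6H4-2-OiPr)(H2IMes) (5 mol %), CH2Cl2, 40 °C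
Reagents that add atoms: methacrolein, CC(=C)C=O
Why: Olefin cross-metathesis of the terminal alkene with excess methacrolein gives the trisubstituted enal with the E geometry (formyl trans to C11) usual for this partner, while the hindered trisubstituted ring alkene should not engage the ruthenium carbene.

Step 24
Reactants: 37 [(5R,6S,9S,10S)-6-acetoxy-4,4,10-trimethyl-9-[(2E)-3-methyl-4-oxobut-2-en-1-yl]-trans-decal-7-en-8-yl]methyl acetate
Product: 38 [(5R,6S,9S,10S)-6-acetoxy-4,4,10-trimethyl-9-[(2E)-3-methylpenta-2,4-dien-1-yl]-trans-decal-7-en-8-yl]methyl acetate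
Conditions: Ph3PCH3Br, KN(SiMe3)2, THF, 0 °C (ylide Ph3P=CH2); then 37, −78 to 0 °C
Reagents that add atoms: methyltriphenylphosphonium bromide, C[P+](c1ccccc1)(c1ccccc1)c1ccccc1.[Br-], used as its ylide
Why: Wittig methylenation of the enal with the non-stabilised ylide at low temperature turns C14 into the terminal vinyl group without touching the C12=C13 geometry, the aldehyde reacting far faster than the two acetates.

**Compound list**

1 | propanal | CCC=O | starting material
2 | cyclohexylamine | NC1CCCCC1 | starting material
3 | N-propylidenecyclohexanamine | CCC=NC1CCCCC1 | intermediate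
4 | 5-bromopent-1-ene | C=CCCCBr | starting material
5 | rac-N-(2-methylhept-6-en-1-ylidene)cyclohexanamine | C=CCCCC(C)C=NC1CCCCC1 | intermediate
6 | rac-2-methylhept-6-enal | C=CCCCC(C)C=O | intermediate
7 | methyl vinyl ketone | CC(=O)C=C | starting material
8 | 1-(2-methylhepta-1,6-dien-1-yl)pyrrolidine | C=CCCCC(C)=CN1CCCC1 | intermediate
9 | rac-2-methyl-2-(3-oxobutyl)hept-6-enal | C=CCCCC(C)(CCC(C)=O)C=O | intermediate
10 | rac-4-methyl-4-(pent-4-en-1-yl)cyclohex-2-en-1-one | C=CCCCC1(C)CCC(=O)C=C1 | intermediate
11 | 4-methyl-4-(pent-4-en-1-yl)cyclohexa-2,5-dien-1-one | C=CCCCC1(C)C=CC(=O)C=C1 | intermediate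
12 | 4-methyl-4-[3-(1,2,4-trioxolan-3-yl)propyl]cyclohexa-2,5-dien-1-one | O=C1C=CC(C)(CCCC2OCOO2)C=C1 | intermediate
13 | 4-(1-methyl-4-oxocyclohexa-2,5-dien-1-yl)butanal | O=CCCCC1(C)C=CC(=O)C=C1 | intermediate
14 | (5S,10R)-10-methyl-cis-decal-1-ene-3,6-dione | C1CCC(=O)[C@H]2CC(=O)C=C[C@@]12C | intermediate
15 | (5R,10R)-10-methyl-trans-decal-1-ene-3,6-dione, systematically (4aR,8aR)-4a-methyl-2,3,4,4a,8,8a-hexahydronaphthalene-1,7-dione | C1CCC(=O)[C@@H]2CC(=O)C=C[C@@]12C | intermediate
16 | (5R,10R)-6,6-ethylenedioxy-10-methyl-trans-decal-1-en-3-one | C1CCC3(OCCO3)[C@@H]2CC(=O)C=C[C@@]12C | intermediate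
17 | (5S,10R)-6,6-ethylenedioxy-4,4,10-trimethyl-trans-decal-1-en-3-one | C1CCC3(OCCO3)[C@@H]2C(C)(C)C(=O)C=C[C@@]12C | intermediate
18 | (5S,10R)-6,6-ethylenedioxy-4,4,10-trimethyl-trans-decalin-3-one | C1CCC3(OCCO3)[C@@H]2C(C)(C)C(=O)CC[C@@]12C | intermediate
19 | (5S,10R)-6,6-ethylenedioxy-4,4,10-trimethyl-trans-decalin-3-one hydrazone | C1CCC3(OCCO3)[C@@H]2C(C)(C)C(=NN)CC[C@@]12C | intermediate
20 | (5R,10S)-6,6-ethylenedioxy-4,4,10-trimethyl-trans-decalin | C1CCC3(OCCO3)[C@@H]2C(C)(C)CCC[C@@]12C | intermediate
21 | (5R,10S)-4,4,10-trimethyl-trans-decalin-6-one | C1CCC(=O)[C@@H]2C(C)(C)CCC[C@@]12C | intermediate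
22 | (5R,10S)-4,4,10-trimethyl-trans-decal-7-en-6-one | C1C=CC(=O)[C@@H]2C(C)(C)CCC[C@@]12C | intermediate
23 | (5R,7R,8R,10S)-7,8-epoxy-4,4,10-trimethyl-trans-decalin-6-one (epoxide anti to the C10 methyl) | C1[C@@H]3[C@@H](O3)C(=O)[C@@H]2C(C)(C)CCC[C@@]12C | intermediate
24 | (5R,7S,8R,10S)-7,8-epoxy-4,4,10-trimethyl-trans-decalin-6-one hydrazone | C1[C@@H]3[C@@H](O3)C(=NN)[C@@H]2C(C)(C)CCC[C@@]12C | intermediate
25 | (5R,8R,10S)-4,4,10-trimethyl-trans-decal-6-en-8-ol (hydroxyl anti to the C10 methyl) | C1[C@@H](O)C=C[C@@H]2C(C)(C)CCC[C@@]12C | intermediate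
26 | (5R,10S)-4,4,10-trimethyl-trans-decal-6-en-8-one | C1C(=O)C=C[C@@H]2C(C)(C)CCC[C@@]12C | intermediate
27 | (5R,9S,10R)-9-[(dimethylamino)methyl]-4,4,10-trimethyl-trans-decal-6-en-8-one (aminomethyl anti to the C10 methyl) | CN(C)C[C@H]1C(=O)C=C[C@@H]2C(C)(C)CCC[C@@]12C | intermediate
28 | trimethyl{[(5R,9S,10R)-4,4,10-trimethyl-8-oxo-trans-decal-6-en-9-yl]methyl}ammonium iodide | C[N+](C)(C)C[C@H]1C(=O)C=C[C@@H]2C(C)(C)CCC[C@@]12C.[I-] | intermediate
29 | (5R,10R)-4,4,10-trimethyl-9-methylidene-trans-decal-6-en-8-one | C=C1C(=O)C=C[C@@H]2C(C)(C)CCC[C@@]12C | intermediate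
30 | (5R,9S,10R)-9-allyl-4,4,10-trimethyl-trans-decal-6-en-8-one (allyl syn to the C10 methyl) | C=CC[C@@H]1C(=O)C=C[C@@H]2C(C)(C)CCC[C@@]12C | intermediate
31 | (5R,8R,9S,10R)-9-allyl-8-{[isopropoxy(dimethyl)silyl]methyl}-4,4,10-trimethyl-trans-decal-6-en-8-ol | C=CC[C@@H]1[C@@](O)(C[Si](C)(C)OC(C)C)C=C[C@@H]2C(C)(C)CCC[C@@]12C | intermediate
32 | (5R,8R,9S,10R)-9-allyl-8-(hydroxymethyl)-4,4,10-trimethyl-trans-decal-6-en-8-ol | C=CC[C@@H]1[C@@](O)(CO)C=C[C@@H]2C(C)(C)CCC[C@@]12C | intermediate
33 | [(5R,8R,9S,10R)-9-allyl-8-hydroxy-4,4,10-trimethyl-trans-decal-6-en-8-yl]methyl acetate | C=CC[C@@H]1[C@@](O)(COC(C)=O)C=C[C@@H]2C(C)(C)CCC[C@@]12C | intermediate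
34 | [(5R,9S,10S)-9-allyl-4,4,10-trimethyl-6-oxo-trans-decal-7-en-8-yl]methyl acetate | C=CC[C@@H]1C(COC(C)=O)=CC(=O)[C@@H]2C(C)(C)CCC[C@@]12C | intermediate
35 | [(5R,6S,9S,10S)-9-allyl-6-hydroxy-4,4,10-trimethyl-trans-decal-7-en-8-yl]methyl acetate (hydroxyl syn to the C10 methyl) | C=CC[C@@H]1C(COC(C)=O)=C[C@H](O)[C@@H]2C(C)(C)CCC[C@@]12C | intermediate
36 | [(5R,6S,9S,10S)-6-acetoxy-9-allyl-4,4,10-trimethyl-trans-decal-7-en-8-yl]methyl acetate | C=CC[C@@H]1C(COC(C)=O)=C[C@H](OC(C)=O)[C@@H]2C(C)(C)CCC[C@@]12C | intermediate
37 | [(5R,6S,9S,10S)-6-acetoxy-4,4,10-trimethyl-9-[(2E)-3-methyl-4-oxobut-2-en-1-yl]-trans-decal-7-en-8-yl]methyl acetate | O=C/C(C)=C/C[C@@H]1C(COC(C)=O)=C[C@H](OC(C)=O)[C@@H]2C(C)(C)CCC[C@@]12C | intermediate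
38 | [(5R,6S,9S,10S)-6-acetoxy-4,4,10-trimethyl-9-[(2E)-3-methylpenta-2,4-dien-1-yl]-trans-decal-7-en-8-yl]methyl acetate (CNP0292756.1) | C=C/C(C)=C/C[C@@H]1C(COC(C)=O)=C[C@H](OC(C)=O)[C@@H]2C(C)(C)CCC[C@@]12C | target

**Step count**

Total: 24 steps. Longest linear sequence: 24 steps (the route is fully linear from propanal).

**Steps most likely to fail**

1. Step 6. Closure through a six-membered transition state may be slower than self-condensation of the aliphatic aldehyde or decay of the carbene, and the two enone arms may be told apart less well than in five-membered closures. The fallback keeps the C5–C6 bond but replaces the carbene-bound acyl anion by a nitronate. Setting out from 13, condensation with hydroxylamine gives 4-(1-methyl-4-oxocyclohexa-2,5-dien-1-yl)butanal oxime F1. Oxidation with NaBO3·4H2O in acetic acid gives 4-methyl-4-(4-nitrobutyl)cyclohexa-2,5-dien-1-one F2. A cinchona-alkaloid thiourea then catalyses the desymmetrising intramolecular nitro-Michael addition to (5S,10R)-10-methyl-6-nitro-cis-decal-1-en-3-one F3 (C6 epimers). A Nef reaction (NaOMe, then cold aqueous H2SO4) followed by DBU equilibration comes back to the route at 15.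

2. Step 8. The second C-methylation may stall, because the incoming methyl must take the axial site on C4 that is syn to both the C10 methyl and one oxygen of the C6 ketal, and O-methylation of the crowded enolate may take over. Setting out from 16, a single methylation (LiN(iPr)2, MeI) gives (5R,10R)-6,6-ethylenedioxy-4,10-dimethyl-trans-decal-1-en-3-one F4 (C4 epimers). LiN(iPr)2 and Me3SiCl convert it into the silyl dienol ether (5S,10R)-6,6-ethylenedioxy-4,10-dimethyl-3-(trimethylsilyloxy)-trans-decala-1,3-diene F5. Simmons–Smith cyclopropanation (Et2Zn, CH2I2) of its electron-rich C3=C4 bond from the open anti face gives the siloxycyclopropane F6. Base-induced opening of the cyclopropanol (NaOH, MeOH) turns the new CH2 into the second methyl group and comes back to the route at 17. The axial methyl is thus put in place by rehybridisation of C4 and not by attack from the hindered face.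

3. Step 20. The [3,3] shift has to deliver chromate oxygen to C6, a site wedged between C5 and the axial methyls; if it is slow, ionisation and elimination of the tertiary allylic alcohol to dienes may dominate. Setting out from 33, a rhenium-oxo-catalysed 1,3-transposition (Ph3SiOReO3, Et2O, low temperature) under non-oxidising conditions should give the secondary allylic alcohol [(5R,9S,10S)-9-allyl-6-hydroxy-4,4,10-trimethyl-trans-decal-7-en-8-yl]methyl acetate F7 as a C6 epimer mixture. The shift is driven by the move from a di- to a trisubstituted alkene and by relief of the syn-axial hydroxyl/methyl contact at C8. Dess–Martin oxidation of F7 comes back to the route at 34.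

**Further compounds**

F1 | step 6 | 4-(1-methyl-4-oxocyclohexa-2,5-dien-1-yl)butanal oxime | ON=CCCCC1(C)C=CC(=O)C=C1
F2 | step 6 | 4-methyl-4-(4-nitrobutyl)cyclohexa-2,5-dien-1-one | CC1(CCCC[N+](=O)[O-])C=CC(=O)C=C1
F3 | step 6 | (5S,10R)-10-methyl-6-nitro-cis-decal-1-en-3-one (C6 epimers) | C1CCC([N+](=O)[O-])[C@H]2CC(=O)C=C[C@@]12C
F4 | step 8 | (5R,10R)-6,6-ethylenedioxy-4,10-dimethyl-trans-decal-1-en-3-one (C4 epimers) | C1CCC3(OCCO3)[C@@H]2C(C)C(=O)C=C[C@@]12C
F5 | step 8 | (5S,10R)-6,6-ethylenedioxy-4,10-dimethyl-3-(trimethylsilyloxy)-trans-decala-1,3-diene | C1CCC3(OCCO3)[C@@H]2C(C)=C(O[Si](C)(C)C)C=C[C@@]12C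
F6 | step 8 | 6,6-ethylenedioxy-4,10-dimethyl-3,4-methano-3-(trimethylsilyloxy)-trans-decal-1-ene (methylene bridge anti to the C10 methyl) | C1CCC3(OCCO3)[C@@H]2[C@@]4(C)C[C@@]4(O[Si](C)(C)C)C=C[C@@]12C
F7 | step 20 | [(5R,9S,10S)-9-allyl-6-hydroxy-4,4,10-trimethyl-trans-decal-7-en-8-yl]methyl acetate (C6 epimers) | C=CC[C@@H]1C(COC(C)=O)=CC(O)[C@@H]2C(C)(C)CCC[C@@]12C
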